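All runs were generated by integration on assumed constants.

Start from the leftover of the two earlier runs, and read the new flask out of it.

| flask | starting material | coupling partner | remark | time |
|---|---|---|---|---|
| Sunday's | 10 mM | 50 mM | run made earlier |  |
| Wednesday's | 15 mM | 50 mM | run made earlier |  |
| flask | 20 mM | 50.0 mM |  | 2.0 min |

- Sunday's (time / s: target / %): 10.0: 3.1; 30.0: 3.7; 60.0: 8.7; 80.0: 11.7; 120: 16.6
- Wednesday's (time / s: target / %): 10.0: 1.0; 20.0: 3.4; 30.0: 4.8; 60.0: 8.4; 120: 15.7

(scatter of a reading: 0.5 percentage points)

- for by-product the crystals are counted in
- as a solid, counted per litre of solution: crystals
- what may be going on: crystals <-> by-product; starting material + coupling partner <-> target + by-product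

* how much target there is at 2.0 min, in percent of the starting material charged
* concentration of by-product in solution at 2.0 min, in percent of saturation

At 120 s, Sunday's run has 83.4 % of its starting material left, counting whatever is not target as unreacted; Wednesday's has 84.3 %. Take minus the natural logarithm of each leftover, divide by time and by coupling partner charged, and average the two. That gives the coupling constant, the rate per unit of starting material and of partner, read here as 0.0294 L mol⁻¹ s⁻¹.

Now climb the ladder for the new flask. The asked time, 2.0 min, is the lowest rung. Next comes the clock of the starting material, one over the constant times the partner charged: 11.4 min, pseudo-first-order, with the partner in excess. Above it stands the partner's own clock, 28.4 min. The asked time is shorter than both, so expect an early flask. My reckoning gives 16.2 % target, with as much by-product, crystals counted in, 3.23 mM. The runs measured target, not dissolved by-product, so I name no saturation value.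

The forecast says 15.5 % (14 % to 17 %), below my figure, and 85 % of saturation (45 % to 105 %): “This is weakly constrained.”

The flask gives 16.0 % target, with by-product at 22.8 % of saturation.

    crystals ⇌ by-product, rate k1*(cs1 - [by-product]) while solid is left; crystals form when [by-product] > cs1 (solubility = 14.0 mM, k = 0.0600 s⁻¹)
    starting material + coupling partner ⇌ target + by-product (K = 20.0, k = 0.0300 L mol⁻¹ s⁻¹)

In this flask, the coupling's relaxation half-life, both ways together, is 6.02 min at the asked time, longer than 2.0 min. At that time this flask holds 84.0 % of the starting material, and dissolved by-product stands at 3.19 mM against a saturation of 14 mM, with crystals at 0 mM.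

Take the neighbour flask with 30 mM of coupling partner. With the coupling constant, its clock reads 18.9 min, and the reckoning gives 10.0 % target; the computed result is 9.91 %.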